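The pyran ring is closed by stitching a one-carbon C–O unit (formaldehyde) between C3 and C8a. The key step exploits the 1,3-relationship of C3 and C8a across C4–C4a: in a 2-fluorodeoxybenzoin, a temporary C4 ketone acidifies C3–H and, sitting ortho to the C8a–F bond on ring A, activates it for SNAr. Carbonate and paraformaldehyde then give the aldol at C3 (C2–C3) and ipso-substitution of fluoride by the new alkoxide (O1–C8a) in one operation, delivering the isoflavanone. The same ketone allows a dynamic kinetic transfer hydrogenation to set C3 as (R); hydrogenolysis removes the C4 oxygen, and ring B is completed by O-prenylation, Claisen rearrangement and a second O-prenylation.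

Key step: step 5

Remark: SEMO stands for the [2-(trimethylsilyl)ethoxy]methoxy group; positions follow isoflavan numbering (O1, C2, C3, C4, C4a to C8a in the chroman, primed numbers on the pendant ring B); the stereocentre C3 of the target is read as (R).

Step 1
Reactants: 1 3-(benzyloxy)phenol
Product: 2 5-(benzyloxy)-2-bromophenol
Conditions: NBS (1.0 equiv), i-Pr2NH (10 mol %), CH2Cl2, −40 to 0 °C
Reagents that add atoms: N-bromosuccinimide, O=C1CCC(=O)N1Br
Why: Amine-mediated ortho-bromination of a phenol: the hydrogen-bonded N-bromoamine should deliver bromine ortho to the OH, and of the two ortho positions the unhindered one para to the benzyloxy group should react rather than the one between the two oxygens.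

Step 2
Reactants: 2 5-(benzyloxy)-2-bromophenol
Product: 3 4-(benzyloxy)-1-bromo-2-(SEMO)benzene
Conditions: SEMCl, K2CO3, DMF, 0 °C to rt
Reagents that add atoms: 2-(trimethylsilyl)ethoxymethyl chloride (SEMCl), C[Si](C)(C)CCOCCl
Why: Williamson-type O-alkylation of the phenoxide with the reactive α-chloro ether should give the SEM ether, which is stable to base, palladium catalysis and hydrogenation and is later removed with fluoride.

Step 3
Reactants: 4 1-(2-fluoro-4-hydroxyphenyl)ethan-1-one
Product: 5 1-[2-fluoro-4-(SEMO)phenyl]ethan-1-one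
Conditions: SEMCl, K2CO3, DMF, 0 °C to rt
Reagents that add atoms: 2-(trimethylsilyl)ethoxymethyl chloride (SEMCl), C[Si](C)(C)CCOCCl
Why: The same phenoxide O-alkylation; carbonate ionises only the phenol (para to the acetyl group) and not the methyl ketone, so C-alkylation is not expected.

Step 4
Reactants: 3 4-(benzyloxy)-1-bromo-2-(SEMO)benzene; 5 1-[2-fluoro-4-(SEMO)phenyl]ethan-1-one
Product: 6 2-[4-(benzyloxy)-2-(SEMO)phenyl]-1-[2-fluoro-4-(SEMO)phenyl]ethan-1-one
Conditions: Pd(OAc)2 (2 mol %), XPhos (4 mol %), K3PO4, toluene, 100 °C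
Reagents that add atoms: none
Why: Palladium-catalysed α-arylation of a methyl ketone enolate (Buchwald–Hartwig type) should join C3 to ring B; the bulky biarylphosphine favours mono-arylation and the mild phosphate base leaves the activated aryl fluoride untouched.

Step 5
Reactants: 6 2-[4-(benzyloxy)-2-(SEMO)phenyl]-1-[2-fluoro-4-(SEMO)phenyl]ethan-1-one
Product: 8 rac-3-[4-(benzyloxy)-2-(SEMO)phenyl]-7-(SEMO)chroman-4-one, via β-hydroxy ketone aldol adduct 7 (not isolated)
Conditions: paraformaldehyde (1.2 equiv CH2O), K2CO3 (1.5 equiv), DMSO, 25 to 50 °C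
Reagents that add atoms: formaldehyde (supplied as paraformaldehyde), C=O
Why: Carbonate in DMSO reversibly enolises 6 at C3 (benzylic and α to the C4 ketone), the enolate adds to formaldehyde (crossed aldol, C2–C3) to give alkoxide 7, and its oxygen O1 attacks C8a, the fluorine-bearing carbon ortho to the C4 carbonyl, through a Meisenheimer intermediate that expels fluoride (intramolecular SNAr, O1–C8a). The closest known reaction types are the hydroxymethylation of deoxybenzoins with formaldehyde and the alkoxide SNAr cyclisation of 2-fluoroaryl β-hydroxy ketones to chroman-4-ones, here run in tandem. The pyranone ring (O1, C2, C3, C4, C4a, C8a) closes by a 6-exo addition–elimination at an aromatic carbon, with the breaking C–F bond outside the new ring. The new stereocentre C3 is formed racemic and is left base-labile on purpose, since it is fixed by the catalyst in step 6. The step needs one hydroxymethylation followed by ring closure faster than dehydration to the α-methylene ketone: the ortho carbonyl makes the SNAr fast, the 7-oxygen is meta to C8a and does not deactivate it, fluoride is the best leaving group, only a small excess of formaldehyde is used, and any 3-hydroxymethyl over-adduct of 8 should revert by retro-aldol.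

Step 6
Reactants: 8 rac-3-[4-(benzyloxy)-2-(SEMO)phenyl]-7-(SEMO)chroman-4-one
Product: 9 (3R,4R)-3-[4-(benzyloxy)-2-(SEMO)phenyl]-7-(SEMO)chroman-4-ol (cis)
Conditions: RuCl(p-cymene)[(R,R)-TsDPEN] (2 mol %), HCO2H/Et3N (5:2), EtOAc, 40 °C
Reagents that add atoms: none
Why: Noyori-type asymmetric transfer hydrogenation with dynamic kinetic resolution: triethylamine racemises the α-aryl ketone through its enol faster than reduction, the (R,R)-catalyst delivers hydride to one carbonyl face to give the (4R)-carbinol and, because hydride enters anti to the 3-aryl group, only the (3R)-ketone is reduced, so both centres should be set as the cis (3R,4R) isomer.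

Step 7
Reactants: 9 (3R,4R)-3-[4-(benzyloxy)-2-(SEMO)phenyl]-7-(SEMO)chroman-4-ol
Product: 10 4-[(3R)-7-(SEMO)chroman-3-yl]-3-(SEMO)phenol
Conditions: H2 (3 bar), Pd(OH)2/C, EtOH–AcOH (20:1), rt
Reagents that add atoms: none
Why: Palladium-catalysed hydrogenolysis should cleave the benzyl ether and the p-alkoxy-activated benzylic C4–OH in one operation, leaving C4 as CH2; C3 takes no part and stays (R).

Step 8
Reactants: 10 4-[(3R)-7-(SEMO)chroman-3-yl]-3-(SEMO)phenol
Product: 11 (3R)-3-[4-(3-methylbut-2-enyloxy)-2-(SEMO)phenyl]-7-(SEMO)chroman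
Conditions: prenyl bromide, K2CO3, acetone, 50 °C
Reagents that add atoms: 1-bromo-3-methylbut-2-ene (prenyl bromide), CC(C)=CCBr
Why: SN2 O-alkylation (Williamson) of the only free phenol, the 4'-OH, with the allylic bromide.

Step 9
Reactants: 11 (3R)-3-[4-(3-methylbut-2-enyloxy)-2-(SEMO)phenyl]-7-(SEMO)chroman
Product: 12 2-(2-methylbut-3-en-2-yl)-4-[(3R)-7-(SEMO)chroman-3-yl]-5-(SEMO)phenol
Conditions: Eu(fod)3 [tris(6,6,7,7,8,8,8-heptafluoro-2,2-dimethyl-3,5-octanedionato)europium] (10 mol %), toluene, 90 °C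
Reagents that add atoms: none
Why: Lewis-acid-catalysed aromatic Claisen [3,3]-sigmatropic rearrangement: the prenyl group is delivered with allylic inversion as a 1,1-dimethylallyl group to the ortho carbon C5', which is unhindered and para to the 2'-oxygen, rather than to C3' between the two oxygens, and tautomerisation restores the 4'-phenol; no stereocentre is formed and C3 is untouched.

Step 10
Reactants: 12 2-(2-methylbut-3-en-2-yl)-4-[(3R)-7-(SEMO)chroman-3-yl]-5-(SEMO)phenol
Product: 13 (3R)-3-[5-(2-methylbut-3-en-2-yl)-4-(3-methylbut-2-enyloxy)-2-(SEMO)phenyl]-7-(SEMO)chroman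
Conditions: prenyl bromide, K2CO3, DMF, 40 °C
Reagents that add atoms: 1-bromo-3-methylbut-2-ene (prenyl bromide), CC(C)=CCBr
Why: Williamson O-alkylation of the hindered 4'-phenoxide, the only free OH, should give the aryl prenyl ether.

Step 11
Reactants: 13 (3R)-3-[5-(2-methylbut-3-en-2-yl)-4-(3-methylbut-2-enyloxy)-2-(SEMO)phenyl]-7-(SEMO)chroman
Product: 14 Manuifolin D, (3R)-3-[2-hydroxy-5-(2-methylbut-3-en-2-yl)-4-(3-methylbut-2-enyloxy)phenyl]chroman-7-ol
Conditions: n-Bu4NF, H2NCH2CH2NH2, DMF, 70 °C; then aq. NH4Cl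
Reagents that add atoms: none
Why: Fluoride attack at silicon fragments both SEM ethers (fluorotrimethylsilane, ethene and formaldehyde, the last scavenged by the diamine) under basic conditions that should spare the acid-labile aryl prenyl ether, the 1,1-dimethylallyl group and C3.

Compound list
1 | 3-(benzyloxy)phenol | Oc1cccc(OCc2ccccc2)c1 | starting material
2 | 5-(benzyloxy)-2-bromophenol | Oc1cc(OCc2ccccc2)ccc1Br | intermediate
3 | 4-(benzyloxy)-1-bromo-2-{[2-(trimethylsilyl)ethoxy]methoxy}benzene | C[Si](C)(C)CCOCOc1cc(OCc2ccccc2)ccc1Br | intermediate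
4 | 1-(2-fluoro-4-hydroxyphenyl)ethan-1-one | CC(=O)c1ccc(O)cc1F | starting material
5 | 1-(2-fluoro-4-{[2-(trimethylsilyl)ethoxy]methoxy}phenyl)ethan-1-one | CC(=O)c1ccc(OCOCC[Si](C)(C)C)cc1F | intermediate
6 | 2-[4-(benzyloxy)-2-(SEMO)phenyl]-1-[2-fluoro-4-(SEMO)phenyl]ethan-1-one | O=C(Cc1ccc(OCc2ccccc2)cc1OCOCC[Si](C)(C)C)c1ccc(OCOCC[Si](C)(C)C)cc1F | intermediate
7 | rac-2-[4-(benzyloxy)-2-(SEMO)phenyl]-1-[2-fluoro-4-(SEMO)phenyl]-3-hydroxypropan-1-one (present as its potassium alkoxide) | O=C(C(CO)c1ccc(OCc2ccccc2)cc1OCOCC[Si](C)(C)C)c1ccc(OCOCC[Si](C)(C)C)cc1F | intermediate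
8 | rac-3-[4-(benzyloxy)-2-(SEMO)phenyl]-7-(SEMO)chroman-4-one | O=C1c2ccc(OCOCC[Si](C)(C)C)cc2OCC1c1ccc(OCc2ccccc2)cc1OCOCC[Si](C)(C)C | intermediate
9 | (3R,4R)-3-[4-(benzyloxy)-2-(SEMO)phenyl]-7-(SEMO)chroman-4-ol (cis) | C[Si](C)(C)CCOCOc1cc(OCc2ccccc2)ccc1[C@@H]1COc2cc(OCOCC[Si](C)(C)C)ccc2[C@@H]1O | intermediate
10 | 4-[(3R)-7-(SEMO)chroman-3-yl]-3-(SEMO)phenol | C[Si](C)(C)CCOCOc1cc(O)ccc1[C@@H]1COc2cc(OCOCC[Si](C)(C)C)ccc2C1 | intermediate
11 | (3R)-3-[4-(3-methylbut-2-enyloxy)-2-(SEMO)phenyl]-7-(SEMO)chroman | C[Si](C)(C)CCOCOc1cc(OCC=C(C)C)ccc1[C@@H]1COc2cc(OCOCC[Si](C)(C)C)ccc2C1 | intermediate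
12 | 2-(2-methylbut-3-en-2-yl)-4-[(3R)-7-(SEMO)chroman-3-yl]-5-(SEMO)phenol | C=CC(C)(C)c1cc([C@@H]2COc3cc(OCOCC[Si](C)(C)C)ccc3C2)c(OCOCC[Si](C)(C)C)cc1O | intermediate
13 | (3R)-3-[5-(2-methylbut-3-en-2-yl)-4-(3-methylbut-2-enyloxy)-2-(SEMO)phenyl]-7-(SEMO)chroman | C=CC(C)(C)c1cc([C@@H]2COc3cc(OCOCC[Si](C)(C)C)ccc3C2)c(OCOCC[Si](C)(C)C)cc1OCC=C(C)C | intermediate
14 | Manuifolin D, (3R)-3-[2-hydroxy-5-(2-methylbut-3-en-2-yl)-4-(3-methylbut-2-enyloxy)phenyl]chroman-7-ol | C=CC(C)(C)c1cc([C@@H]2COc3cc(O)ccc3C2)c(O)cc1OCC=C(C)C | target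

Total step count: 11. Longest linear sequence: 10 steps (steps 1, 2 and 4 to 11, from 1).

Steps most likely to fail

Step 5 (key step). The aldol adduct may dehydrate to the α-methylene ketone and oligomerise, or a second hydroxymethylation may outrun the ring closure. The fallback sets out from 6. C-Formylation with ethyl formate and NaH in THF, then warming in DMF, lets the enolate oxygen of the α-formyl ketone displace fluoride by SNAr. This gives the isoflavone 3-[4-(benzyloxy)-2-(SEMO)phenyl]-7-(SEMO)-4H-chromen-4-one F1, which has no enolisable sp3 centre that can over-react. F1 is then taken with RuCl(p-cymene)[(R,R)-TsDPEN] and HCO2Na through the one-pot conjugate reduction and dynamic kinetic transfer hydrogenation of isoflavones, and comes back to the route at 9.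

Step 9. The rearrangement may go in part to C3' between the two oxygens, or the ortho-(1,1-dimethylallyl)phenol may react further on heating (cyclisation onto the phenol, loss of the allyl group). The fallback sets out from 10. Bromination with NBS at low temperature, ortho to the free 4'-OH and para to the 2'-oxygen, gives 2-bromo-4-[(3R)-7-(SEMO)chroman-3-yl]-5-(SEMO)phenol F2. A ligand-controlled γ-selective Suzuki–Miyaura coupling with 3-methylbut-2-enylboronic acid pinacol ester [Pd(OAc)2, bulky biarylphosphine, K3PO4, THF/H2O] then installs the 1,1-dimethylallyl group. The fallback comes back at 12 and bypasses 11.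

Step 7. Cleavage of the C4–O bond may be slow, or acid may cause dehydration to the isoflav-3-ene and re-hydrogenation, which would erode the C3 configuration. The fallback sets out from 9. Acylation with 1,1'-thiocarbonyldiimidazole gives O-[(3R,4R)-3-[4-(benzyloxy)-2-(SEMO)phenyl]-7-(SEMO)chroman-4-yl] imidazole-1-carbothioate F3. Barton–McCombie deoxygenation (Bu3SnH, AIBN, toluene, 90 °C) proceeds through a C4 radical that does not involve C3, and gives (3R)-3-[4-(benzyloxy)-2-(SEMO)phenyl]-7-(SEMO)chroman F4. Neutral debenzylation (H2, Pd/C, EtOAc) comes back to the route at 10.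

Further compounds
F1 | step 5 | 3-[4-(benzyloxy)-2-(SEMO)phenyl]-7-(SEMO)-4H-chromen-4-one | O=c1c(-c2ccc(OCc3ccccc3)cc2OCOCC[Si](C)(C)C)coc2cc(OCOCC[Si](C)(C)C)ccc12
F2 | step 9 | 2-bromo-4-[(3R)-7-(SEMO)chroman-3-yl]-5-(SEMO)phenol | Brc1cc([C@@H]2COc3cc(OCOCC[Si](C)(C)C)ccc3C2)c(OCOCC[Si](C)(C)C)cc1O
F3 | step 7 | O-[(3R,4R)-3-[4-(benzyloxy)-2-(SEMO)phenyl]-7-(SEMO)chroman-4-yl] imidazole-1-carbothioate | C[Si](C)(C)CCOCOc1cc(OCc2ccccc2)ccc1[C@@H]1COc2cc(OCOCC[Si](C)(C)C)ccc2[C@@H]1OC(=S)n1ccnc1
F4 | step 7 | (3R)-3-[4-(benzyloxy)-2-(SEMO)phenyl]-7-(SEMO)chroman | C[Si](C)(C)CCOCOc1cc(OCc2ccccc2)ccc1[C@@H]1COc2cc(OCOCC[Si](C)(C)C)ccc2C1
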